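**Plan**

- Retrosynthesis first ties the C1 carboxyl and the C8 hydroxyl of the nonanoic acid chain back into a nine-membered lactone. It then cuts the pyranone at C4a–C4, C4–C3 and O1–C2 into 2-iodo-5-methoxyresorcinol, carbon monoxide and a terminal alkyne. Last, it removes the ring oxygen at C8 (Baeyer–Villiger in reverse) and cuts the C8–C9 bond, leaving cyclooctanone and a silylated propargyl bromide.
- Enabling feature: C1 (carboxyl), the six methylenes C2–C7 and the carbinol carbon C8 are eight contiguous carbons, the ring of a cyclooctanone whose α-carbon carries C9, the CH2 bound to chromone C2. In addition, C4a of the chromone lies between O1 and the 5-OH, so a mirror-symmetric resorcinol can supply ring A.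
- Forward order: the bought eight-membered carbocycle is α-propargylated and expanded by oxygen insertion to the nine-membered lactone, which masks hydroxyl and acid together. The pyranone ring is then closed onto the bought benzene ring by carbonylative alkyne annulation, and the lactone is opened last.
- Stereochemistry: the single stereocentre (C8, R) is set as a C–C stereocentre by alkylation of the RAMP-hydrazone azaenolate and becomes the carbinol with retention in the Baeyer–Villiger migration. No later step touches it.

Key step: step 5

Remark: the C=N geometry of the hydrazones, the C=C geometry of the enaminone intermediate and the hemiketal carbon of the peracid adduct are left undefined, since none of them is carried into the product.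

**Route**

Step 1
Reactants: 1 cyclooctanone; 2 (R)-1-amino-2-(methoxymethyl)pyrrolidine (RAMP)
Product: 3 (R)-N-cyclooctylidene-2-(methoxymethyl)pyrrolidin-1-amine
Conditions: cyclohexane, reflux, water separator
Reagents that add atoms: none
Why: Hydrazone formation by condensation of the ketone with the N-amino group is an equilibrium that azeotropic removal of water should drive to completion despite the sluggish carbonyl of the eight-membered ring.

Step 2
Reactants: 3 (R)-N-cyclooctylidene-2-(methoxymethyl)pyrrolidin-1-amine; 4 3-bromo-1-(trimethylsilyl)prop-1-yne
Product: 6 (R)-2-(methoxymethyl)-N-{(R)-2-[3-(trimethylsilyl)prop-2-yn-1-yl]cyclooctylidene}pyrrolidin-1-amine, via lithium azaenolate 5 (not isolated)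
Conditions: LiN(iPr)2 (LDA), THF, 0 °C; then 4, −100 °C → rt
Reagents that add atoms: none
Why: In this RAMP-hydrazone α-alkylation, deprotonation should give the lithium-chelated azaenolate 5 with E C=C and Z C–N geometry, whose faces are differentiated by the methoxymethylpyrrolidine, so that the propargylic bromide is taken up from the open face and the new α-stereocentre is set as R (the enantiomeric auxiliary would give S), the silyl cap removing the acidic alkyne proton and suppressing allene formation; the enantiomeric purity would be checked by chiral gas chromatography on the ketone released in step 4.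

Step 3
Reactants: 6 (R)-2-(methoxymethyl)-N-{(R)-2-[3-(trimethylsilyl)prop-2-yn-1-yl]cyclooctylidene}pyrrolidin-1-amine
Product: 7 (R)-2-(methoxymethyl)-N-[(R)-2-(prop-2-yn-1-yl)cyclooctylidene]pyrrolidin-1-amine
Conditions: K2CO3 (cat.), MeOH, rt
Reagents that add atoms: none
Why: Base-catalysed methanolysis of the C(sp)–Si bond (protodesilylation of an alkynylsilane) is carried out at this stage because the α-centre is configurationally safe as the hydrazone and no ester is yet present that methoxide could open.

Step 4
Reactants: 7 (R)-2-(methoxymethyl)-N-[(R)-2-(prop-2-yn-1-yl)cyclooctylidene]pyrrolidin-1-amine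
Product: 8 (R)-2-(prop-2-yn-1-yl)cyclooctanone
Conditions: sat. aq. (CO2H)2, Et2O, rt, two-phase
Reagents that add atoms: water, O
Why: Two-phase acidic hydrolysis of the hydrazone with oxalic acid should release the ketone into the ether layer while the auxiliary is held in the water layer as its oxalate for recovery, conditions known to leave an α-stereocentre intact, and the ketone is taken on at once without contact with base.

Step 5
Reactants: 8 (R)-2-(prop-2-yn-1-yl)cyclooctanone
Product: 10 (R)-9-(prop-2-yn-1-yl)oxonan-2-one, via Criegee adduct 9 (not isolated)
Conditions: urea·H2O2, (CF3CO)2O, Na2HPO4, CH2Cl2, 0 °C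
Reagents that add atoms: urea–hydrogen peroxide, NC(N)=O.OO (its peroxide oxygen is passed on through trifluoroperacetic acid, OOC(=O)C(F)(F)F, formed in the flask with trifluoroacetic anhydride)
Why: The peracid adds to the ketone carbonyl to give the Criegee adduct 9, and the ring carbon antiperiplanar to the breaking O–O bond shifts from carbon to oxygen in a concerted 1,2-migration with loss of trifluoroacetate (Baeyer–Villiger oxidation; the closest known case is the oxidation of 2-alkylcycloalkanones to ω-alkyl lactones). The nine-membered lactone ring is therefore formed by ring expansion, insertion of oxygen into the C1–C2 bond of the eight-membered ketone, and not by a cyclisation, which is why this otherwise unfavourable medium ring is reached easily. No new stereocentre is created: the migrating carbon keeps its configuration, and since oxygen takes the priority position of the former carbonyl carbon the descriptor stays R. Regioselectivity between the two α-carbons is needed and is secured by the higher migratory aptitude of the secondary, propargyl-bearing carbon over the ring CH2. Chemoselectivity over the terminal alkyne follows from its low reactivity towards electrophilic peracids at 0 °C, a strong peracid being chosen because the transannularly strained cyclooctanone carbonyl adds nucleophiles reluctantly. The phosphate buffer holds back acid-catalysed enolisation of the α-centre, and once the lactone has formed that centre is no longer epimerisable and both the hydroxyl and the carboxyl of the target are masked without any protecting group.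

Step 6
Reactants: 11 5-methoxyresorcinol (5-methoxybenzene-1,3-diol)
Product: 12 1-methoxy-3,5-bis(methoxymethoxy)benzene
Conditions: NaH, MOMCl, DMF, 0 °C → rt
Reagents that add atoms: chloromethyl methyl ether (MOMCl), COCCl
Why: O-Alkylation of the bis-phenoxide with the hard chloromethyl ether (Williamson-type acetal formation) should give the bis-acetal, which protects both phenols against the organolithium and provides the two cooperating directing groups for the next step.

Step 7
Reactants: 12 1-methoxy-3,5-bis(methoxymethoxy)benzene
Product: 14 2-iodo-5-methoxy-1,3-bis(methoxymethoxy)benzene, via aryllithium 13 (not isolated)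
Conditions: n-BuLi, THF, 0 °C; then I2, −78 °C → rt
Reagents that add atoms: iodine, II
Why: Directed ortho-metalation should take place at C2, the only position flanked by two chelating OCH2OCH3 groups and therefore more acidic and better coordinated than C4 or C6, and the aryllithium 13 is then trapped by iodine (iodinolysis of the C–Li bond).

Step 8
Reactants: 14 2-iodo-5-methoxy-1,3-bis(methoxymethoxy)benzene
Product: 15 2-iodo-5-methoxybenzene-1,3-diol (2-iodo-5-methoxyresorcinol)
Conditions: HCl (2 M in MeOH), rt, dark
Reagents that add atoms: none
Why: Acid-catalysed acetal exchange with methanol cleaves both methoxymethyl ethers (transacetalisation to dimethoxymethane), and mild acid at room temperature in the dark is chosen so that the electron-rich aryl iodide is not protodeiodinated; the free iodoresorcinol is used without storage.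

Step 9
Reactants: 10 (R)-9-(prop-2-yn-1-yl)oxonan-2-one; 15 2-iodo-5-methoxybenzene-1,3-diol; 16 carbon monoxide
Product: 19 (R)-9-[(5-hydroxy-7-methoxy-4-oxo-4H-chromen-2-yl)methyl]oxonan-2-one, via ynone 17 (not isolated), via enaminone 18 (not isolated)
Conditions: PdCl2(PPh3)2 (5 mol %), Ph2P(CH2)3PPh2 (5 mol %), Et2NH (5 equiv), THF, CO (1 atm), 50 °C
Reagents that add atoms: none
Why: In this palladium-catalysed carbonylative Sonogashira annulation of an ortho-iodophenol with a terminal alkyne, oxidative addition of the C–I bond to zerovalent palladium, CO insertion and alkynylation should give ynone 17, diethylamine adds to it to give enaminone 18, and the ortho hydroxyl then closes the pyranone 6-endo-trig by addition–elimination with loss of the amine, the two hydroxyls being equivalent by symmetry so that the second one becomes the chelated 5-OH, while the absence of copper salts and strong base and the moderate temperature should spare the lactone and its carbinol centre.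

Step 10
Reactants: 19 (R)-9-[(5-hydroxy-7-methoxy-4-oxo-4H-chromen-2-yl)methyl]oxonan-2-one
Product: 21 Penithochromone S [(R)-8-hydroxy-9-(5-hydroxy-7-methoxy-4-oxo-4H-chromen-2-yl)nonanoic acid], via dilithium salt 20 (not isolated)
Conditions: LiOH (3 equiv), THF/H2O, 0 °C → rt; then 1 M HCl to pH 3
Reagents that add atoms: lithium hydroxide, [Li+].[OH-]
Why: Saponification of the lactone by acyl–oxygen cleavage leaves the C8–O bond and hence the R configuration untouched, the phenoxide formed first deactivates the chromone towards hydroxide, and the released hydroxy acid 21 cannot close back to a nine-membered ring on mild acidification.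

**Compound list**

1 | cyclooctanone | O=C1CCCCCCC1 | starting material
2 | (R)-1-amino-2-(methoxymethyl)pyrrolidine (RAMP) | COC[C@H]1CCCN1N | starting material
3 | (R)-N-cyclooctylidene-2-(methoxymethyl)pyrrolidin-1-amine | COC[C@H]1CCCN1N=C1CCCCCCC1 | intermediate
4 | 3-bromo-1-(trimethylsilyl)prop-1-yne | C[Si](C)(C)C#CCBr | starting material
5 | lithium (E)-cyclooct-1-en-1-yl[(R)-2-(methoxymethyl)pyrrolidin-1-yl]amide (lithium azaenolate) | [Li]N(N1CCC[C@@H]1COC)/C1=C/CCCCCC1 | intermediate (not isolated)
6 | (R)-2-(methoxymethyl)-N-{(R)-2-[3-(trimethylsilyl)prop-2-yn-1-yl]cyclooctylidene}pyrrolidin-1-amine | C[Si](C)(C)C#CC[C@H]1CCCCCCC1=NN1CCC[C@@H]1COC | intermediate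
7 | (R)-2-(methoxymethyl)-N-[(R)-2-(prop-2-yn-1-yl)cyclooctylidene]pyrrolidin-1-amine | C#CC[C@H]1CCCCCCC1=NN1CCC[C@@H]1COC | intermediate
8 | (R)-2-(prop-2-yn-1-yl)cyclooctanone | C#CC[C@H]1CCCCCCC1=O | intermediate
9 | (2R)-1-hydroxy-2-(prop-2-yn-1-yl)cyclooctyl 2,2,2-trifluoroethaneperoxoate (Criegee adduct) | C#CC[C@H]1CCCCCCC1(O)OOC(=O)C(F)(F)F | intermediate (not isolated)
10 | (R)-9-(prop-2-yn-1-yl)oxonan-2-one | C#CC[C@H]1CCCCCCC(=O)O1 | intermediate
11 | 5-methoxyresorcinol (5-methoxybenzene-1,3-diol) | COc1cc(O)cc(O)c1 | starting material
12 | 1-methoxy-3,5-bis(methoxymethoxy)benzene | COCOc1cc(OC)cc(OCOC)c1 | intermediate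
13 | [4-methoxy-2,6-bis(methoxymethoxy)phenyl]lithium | [Li]c1c(OCOC)cc(OC)cc1OCOC | intermediate (not isolated)
14 | 2-iodo-5-methoxy-1,3-bis(methoxymethoxy)benzene | COCOc1cc(OC)cc(OCOC)c1I | intermediate
15 | 2-iodo-5-methoxybenzene-1,3-diol | COc1cc(O)c(I)c(O)c1 | intermediate
16 | carbon monoxide | [C-]#[O+] | starting material
17 | (R)-9-[4-(2,6-dihydroxy-4-methoxyphenyl)-4-oxobut-2-yn-1-yl]oxonan-2-one (ynone) | COc1cc(O)c(C(=O)C#CC[C@H]2CCCCCCC(=O)O2)c(O)c1 | intermediate (not isolated)
18 | (R)-9-[2-(diethylamino)-4-(2,6-dihydroxy-4-methoxyphenyl)-4-oxobut-2-en-1-yl]oxonan-2-one (enaminone) | CCN(CC)C(C[C@H]1CCCCCCC(=O)O1)=CC(=O)c1c(O)cc(OC)cc1O | intermediate (not isolated)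
19 | (R)-9-[(5-hydroxy-7-methoxy-4-oxo-4H-chromen-2-yl)methyl]oxonan-2-one | COc1cc(O)c2c(=O)cc(C[C@H]3CCCCCCC(=O)O3)oc2c1 | intermediate
20 | dilithium (R)-8-hydroxy-9-(7-methoxy-5-oxido-4-oxo-4H-chromen-2-yl)nonanoate | [Li+].[Li+].COc1cc([O-])c2c(=O)cc(C[C@H](O)CCCCCCC(=O)[O-])oc2c1 | intermediate (not isolated)
21 | Penithochromone S, (R)-8-hydroxy-9-(5-hydroxy-7-methoxy-4-oxo-4H-chromen-2-yl)nonanoic acid | COc1cc(O)c2c(=O)cc(C[C@H](O)CCCCCCC(=O)O)oc2c1 | target

**Step count and risks**

Total step count: 10. Longest linear sequence: 7 steps (steps 1–5, 9 and 10, from cyclooctanone); the arene branch (steps 6–8) joins at step 9.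

Most likely to fail, step 9. Several processes could divert the carbonylation and alkynylation sequence:
- capture of the acylpalladium intermediate by diethylamine or by a phenol (amide or aryl ester formation);
- direct alkynylation without CO uptake, followed by closure to a benzofuran;
- base-induced elimination of the lactone carboxylate from the activated CH2 next to the ynone.

The fallback separates C–C bond formation from ring closure and uses no CO and no free phenol in the coupling. It sets out from bis-acetal 12 and lactone 10 and comes back to the route at chromone lactone 19. Aryllithium 13, made as in step 7, would be quenched with CO2 to give 4-methoxy-2,6-bis(methoxymethoxy)benzoic acid F1. 1-Chloro-N,N,2-trimethylprop-1-en-1-amine in CH2Cl2 should convert F1 under neutral conditions, which spare the acetals, into 4-methoxy-2,6-bis(methoxymethoxy)benzoyl chloride F2. Acyl Sonogashira coupling of F2 with 10 (PdCl2(PPh3)2, CuI, Et3N, THF, rt) would give the protected ynone (R)-9-{4-[4-methoxy-2,6-bis(methoxymethoxy)phenyl]-4-oxobut-2-yn-1-yl}oxonan-2-one F3. Conjugate addition of Et2NH in EtOH at rt should then give the enaminone (R)-9-{2-(diethylamino)-4-[4-methoxy-2,6-bis(methoxymethoxy)phenyl]-4-oxobut-2-en-1-yl}oxonan-2-one F4. Aqueous HCl in THF should remove both acetals and let a freed phenol displace the amine, closing the pyranone to 19.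

Second, step 5. Addition of the peracid to the transannularly hindered carbonyl may be so slow that prolonged exposure lets oxidation of the free terminal alkyne and acid-catalysed enolisation of the α-centre compete. The fallback keeps the alkyne silyl-capped through the oxidation so that excess peracid and longer times can be used. It sets out from silylated hydrazone 6 and comes back at lactone 10. Two-phase oxalic acid cleavage of 6 would give (R)-2-[3-(trimethylsilyl)prop-2-yn-1-yl]cyclooctanone F5. The same buffered Baeyer–Villiger oxidation, now run with excess peracid, should give (R)-9-[3-(trimethylsilyl)prop-2-yn-1-yl]oxonan-2-one F6. Bu4NF buffered with AcOH in THF at 0 °C would then remove the silyl group without opening the lactone and deliver 10.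

Third, step 10. Hydroxide may deprotonate the CH2 at C2 of the chromone and expel the lactone carboxylate by vinylogous elimination, or add to C2 and open the pyranone, faster than it cleaves the lactone. The fallback reverses the order of lactone opening and annulation so that hydroxide never meets the chromone. It sets out from lactone 10 and comes back at target 21. LiOH in THF/water would open 10, which carries no base-sensitive group, to (R)-8-hydroxyundec-10-ynoic acid F7 after acidification. F7, as its diethylammonium salt, would then be submitted with 15 and 16 to the conditions of step 9. The sequence should pass through the ynone acid (R)-12-(2,6-dihydroxy-4-methoxyphenyl)-8-hydroxy-12-oxododec-10-ynoic acid F8 and the enaminone acid (R)-10-(diethylamino)-12-(2,6-dihydroxy-4-methoxyphenyl)-8-hydroxy-12-oxododec-10-enoic acid F9 and give 21 directly. A free hydroxyl is a far poorer leaving group than the lactone carboxylate, so the elimination pathway is also weakened.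

**Further compounds**

F1 | step 9 | 4-methoxy-2,6-bis(methoxymethoxy)benzoic acid | COCOc1cc(OC)cc(OCOC)c1C(=O)O
F2 | step 9 | 4-methoxy-2,6-bis(methoxymethoxy)benzoyl chloride | COCOc1cc(OC)cc(OCOC)c1C(=O)Cl
F3 | step 9 | (R)-9-{4-[4-methoxy-2,6-bis(methoxymethoxy)phenyl]-4-oxobut-2-yn-1-yl}oxonan-2-one | COCOc1cc(OC)cc(OCOC)c1C(=O)C#CC[C@H]1CCCCCCC(=O)O1
F4 | step 9 | (R)-9-{2-(diethylamino)-4-[4-methoxy-2,6-bis(methoxymethoxy)phenyl]-4-oxobut-2-en-1-yl}oxonan-2-one | CCN(CC)C(C[C@H]1CCCCCCC(=O)O1)=CC(=O)c1c(OCOC)cc(OC)cc1OCOC
F5 | step 5 | (R)-2-[3-(trimethylsilyl)prop-2-yn-1-yl]cyclooctanone | C[Si](C)(C)C#CC[C@H]1CCCCCCC1=O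
F6 | step 5 | (R)-9-[3-(trimethylsilyl)prop-2-yn-1-yl]oxonan-2-one | C[Si](C)(C)C#CC[C@H]1CCCCCCC(=O)O1
F7 | step 10 | (R)-8-hydroxyundec-10-ynoic acid | C#CC[C@H](O)CCCCCCC(=O)O
F8 | step 10 | (R)-12-(2,6-dihydroxy-4-methoxyphenyl)-8-hydroxy-12-oxododec-10-ynoic acid | COc1cc(O)c(C(=O)C#CC[C@H](O)CCCCCCC(=O)O)c(O)c1
F9 | step 10 | (R)-10-(diethylamino)-12-(2,6-dihydroxy-4-methoxyphenyl)-8-hydroxy-12-oxododec-10-enoic acid | CCN(CC)C(C[C@H](O)CCCCCCC(=O)O)=CC(=O)c1c(O)cc(OC)cc1O
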